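**Retrosynthetic overview**
1. The free CO2H is unveiled last from a 2-(trimethylsilyl)ethyl ester by fluoride, which leaves the secondary acetate alone.
2. Enabling feature: the benzene ring (C1 CO2H, C2 OH, C4 OH, C6 chain) is a folded 3,5,7-triketo acid whose ring carbon C6 was a ketone. The two chain CH2 groups next to the ring (C1', C2') can therefore be a vinyl group on that ketone, a radical acceptor at C2'.
3. Key disconnection C2'–C3': the primary C3' radical from the N-acyloxyphthalimide of (7Z,9R)-9-acetoxytetradec-7-enoic acid adds to the vinyl ketone of a diketo-dioxinone (masked tetraketide). In the same pot the dioxinone is opened through its acylketene with Me3SiCH2CH2OH and the triketo ester is folded by aldol condensation.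
4. Fragments: the redox-active ester comes from (R)-oct-1-yn-3-ol (stereocentre bought) and 6-bromohexanoic acid, with Lindlar reduction for the Z-alkene. The vinyl diketo-dioxinone comes from 2,2,6-trimethyl-1,3-dioxin-4-one, acetyl chloride and acrolein.
5. Ring order: the benzene ring is the only ring; it is formed in the key step, directly after the fragment-joining C–C bond.

Key step: step 8

Remark 1: the carbinol carbon of the target is (R) (O > alkenyl C > pentyl C > H), so commercial (R)-oct-1-yn-3-ol supplies it.
Remark 2: β-dicarbonyl compounds are drawn as keto tautomers although they are largely enolised; lithium salts formed by deprotonation are treated as forms of the numbered compound.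

**Step 1**
Reactants: 1 (R)-oct-1-yn-3-ol; 2 6-bromohexanoic acid
Product: 3 (R)-9-hydroxytetradec-7-ynoic acid
Conditions: n-BuLi (3.1 equiv in total), THF/DMPU, −78 °C → rt; aq. HCl
Reagents that add atoms: none
Why: Alkylation of a lithium acetylide with a primary bromide (SN2) in which, after triple deprotonation, the acetylide carbon is by far the best nucleophile while the lithium alkoxide and carboxylate are spectators, and the carbinol stereocentre bought with 1 is not involved.

**Step 2**
Reactants: 3 (R)-9-hydroxytetradec-7-ynoic acid
Product: 4 (7Z,9R)-9-hydroxytetradec-7-enoic acid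
Conditions: H2 (1 atm), Lindlar catalyst, quinoline, EtOAc, rt
Reagents that add atoms: none
Why: Lindlar semihydrogenation delivers both hydrogens syn on the poisoned Pd surface, so only the Z-alkene should form and reduction should stop at the alkene, with the allylic stereocentre untouched.

**Step 3**
Reactants: 4 (7Z,9R)-9-hydroxytetradec-7-enoic acid
Product: 5 1,3-dioxoisoindolin-2-yl (7Z,9R)-9-hydroxytetradec-7-enoate
Conditions: N-hydroxyphthalimide, DIC, DMAP (5 mol%), CH2Cl2, 0 °C → rt
Reagents that add atoms: N-hydroxyphthalimide, O=C1c2ccccc2C(=O)N1O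
Why: Carbodiimide (Steglich-type) esterification in which the acidic N–OH of N-hydroxyphthalimide captures the O-acylisourea much faster than the hindered secondary allylic alcohol, giving the redox-active ester needed for radical generation.

**Step 4**
Reactants: 5 1,3-dioxoisoindolin-2-yl (7Z,9R)-9-hydroxytetradec-7-enoate
Product: 6 1,3-dioxoisoindolin-2-yl (7Z,9R)-9-acetoxytetradec-7-enoate
Conditions: Ac2O, pyridine, DMAP (cat.), CH2Cl2, 0 °C
Reagents that add atoms: acetic anhydride, CC(=O)OC(C)=O
Why: DMAP-catalysed acetylation of the secondary alcohol proceeds with retention (the C–O bond is not broken) and should be fast enough at 0 °C that the active ester is not attacked.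

**Step 5**
Reactants: 7 2,2,6-trimethyl-4H-1,3-dioxin-4-one
Product: 8 2,2-dimethyl-6-(2-oxopropyl)-4H-1,3-dioxin-4-one
Conditions: LiHMDS, THF, −78 °C; AcCl (0.5 equiv per dienolate), −78 °C; aq. HCl
Reagents that add atoms: acetyl chloride, CC(=O)Cl
Why: γ-C-Acylation (vinylogous Claisen condensation) of the lithium dienolate of the dioxinone with acetyl chloride, in which the second equivalent of dienolate absorbs the acidic proton of the β-keto product and so prevents double acylation.

**Step 6**
Reactants: 8 2,2-dimethyl-6-(2-oxopropyl)-4H-1,3-dioxin-4-one; 9 acrolein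
Product: 10 6-(4-hydroxy-2-oxohex-5-en-1-yl)-2,2-dimethyl-4H-1,3-dioxin-4-one (racemic)
Conditions: LDA (commercial solution, 2.2 equiv), THF, −78 °C; acrolein, −78 °C; AcOH quench
Reagents that add atoms: none
Why: Aldol addition of the dianion of the β-keto-dioxinone, which reacts at its terminal, last-formed and most nucleophilic carbon and adds 1,2 to acrolein at −78 °C; the new carbinol centre forms as a racemate, which does not matter because step 7 removes it.

**Step 7**
Reactants: 10 6-(4-hydroxy-2-oxohex-5-en-1-yl)-2,2-dimethyl-4H-1,3-dioxin-4-one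
Product: 11 6-(2,4-dioxohex-5-en-1-yl)-2,2-dimethyl-4H-1,3-dioxin-4-one
Conditions: Dess–Martin periodinane (1.1 equiv), CH2Cl2, 0 °C; rapid filtration, BHT (trace), used at once
Reagents that add atoms: none
Why: Dess–Martin oxidation of the allylic β-hydroxy ketone under base-free conditions should give the enolised vinyl β-diketone without starting the aldol aromatisation or conjugate additions that a base would cause, and it removes the racemic carbinol centre.

**Step 8**
Reactants: 6 1,3-dioxoisoindolin-2-yl (7Z,9R)-9-acetoxytetradec-7-enoate; 11 6-(2,4-dioxohex-5-en-1-yl)-2,2-dimethyl-4H-1,3-dioxin-4-one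
Product: 15 2-(trimethylsilyl)ethyl 2-[(8Z,10R)-10-acetoxypentadec-8-en-1-yl]-4,6-dihydroxybenzoate, via diketo-dioxinone Giese adduct 12 (not isolated), via acylketene 13 (not isolated), via triketo ester 14 (not isolated)
Conditions: 6 (1.0 equiv), 11 (1.5 equiv), Ru(bpy)3(PF6)2 (1 mol%), Hantzsch ester (1.5 equiv), CH2Cl2 (0.3 M), blue LEDs, rt; solvent switch to PhMe, TMSCH2CH2OH (3 equiv), 110 °C; then Et3N, rt; aq. citric acid
Reagents that add atoms: 2-(trimethylsilyl)ethanol, C[Si](C)(C)CCO
Why: Single-electron reduction of the N-acyloxyphthalimide 6 by the photoreduced Ru catalyst (Hantzsch ester as terminal reductant) releases CO2 and phthalimide and gives the primary alkyl radical, which adds to the unsubstituted terminal CH2 of the vinyl ketone of 11 (decarboxylative Giese addition), and the stabilised α-carbonyl radical takes a hydrogen atom from the Hantzsch ester to give 12. Heating 12 extrudes acetone by retro-[4+2] fragmentation of the dioxinone, the acylketene 13 is captured by 2-(trimethylsilyl)ethanol to give the triketo ester 14, and triethylamine then enolises C2 (between the ester and the C3 ketone), which adds to the C7 ketone, after which loss of water and enolisation of the C3 and C5 carbonyls give the benzene ring. The closest known reaction types are the photoredox Giese addition of redox-active esters to enones and the thermolysis, ketene-trapping and aromatisation sequence of diketo-dioxinones. The one ring is closed by an intramolecular aldol condensation in the 6-(enolexo)-exo-trig mode (C2 onto C7). No stereocentre is formed, and the existing carbinol centre and the Z-alkene are remote from all reacting sites, with no thiyl, silyl or metal-hydride species present that could isomerise the alkene. The step needs the radical to add intermolecularly before it closes 6-exo onto the internal alkene or shifts an allylic hydrogen (secured by the doubly activated, unhindered vinyl ketone in excess at high concentration), and it needs aldol rather than Claisen or lactone closure of 14 (secured by the amine base, under which the C7 ketone is a better electrophile than the ester carbon).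

**Step 9**
Reactants: 15 2-(trimethylsilyl)ethyl 2-[(8Z,10R)-10-acetoxypentadec-8-en-1-yl]-4,6-dihydroxybenzoate
Product: 16 2-[(8Z,10R)-10-acetoxypentadec-8-en-1-yl]-4,6-dihydroxybenzoic acid (CNP0288291.1)
Conditions: TBAF (3.5 equiv), THF, 0 °C; dilute aq. HCl to pH 3, cold
Reagents that add atoms: none
Why: Fluoride attacks silicon and the 2-(trimethylsilyl)ethyl ester fragments by β-elimination to ethylene, Me3SiF and the carboxylate without any acyl substitution, so the secondary allylic acetate, the Z-alkene and the stereocentre should be retained, and the cold work-up at pH 3 avoids decarboxylation of the 2,4-dihydroxybenzoic acid.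

**Compound list**
1 | (R)-oct-1-yn-3-ol | CCCCC[C@H](C#C)O | starting material
2 | 6-bromohexanoic acid | OC(=O)CCCCCBr | starting material
3 | (R)-9-hydroxytetradec-7-ynoic acid | CCCCC[C@H](C#CCCCCCC(=O)O)O | intermediate
4 | (7Z,9R)-9-hydroxytetradec-7-enoic acid | CCCCC[C@H](/C=C\CCCCCC(=O)O)O | intermediate
5 | 1,3-dioxoisoindolin-2-yl (7Z,9R)-9-hydroxytetradec-7-enoate | CCCCC[C@H](/C=C\CCCCCC(=O)ON1C(=O)c2ccccc2C1=O)O | intermediate
6 | 1,3-dioxoisoindolin-2-yl (7Z,9R)-9-acetoxytetradec-7-enoate | CCCCC[C@H](/C=C\CCCCCC(=O)ON1C(=O)c2ccccc2C1=O)OC(C)=O | intermediate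
7 | 2,2,6-trimethyl-4H-1,3-dioxin-4-one | CC1=CC(=O)OC(C)(C)O1 | starting material
8 | 2,2-dimethyl-6-(2-oxopropyl)-4H-1,3-dioxin-4-one | CC(=O)CC1=CC(=O)OC(C)(C)O1 | intermediate
9 | acrolein | C=CC=O | starting material
10 | 6-(4-hydroxy-2-oxohex-5-en-1-yl)-2,2-dimethyl-4H-1,3-dioxin-4-one (racemic) | C=CC(O)CC(=O)CC1=CC(=O)OC(C)(C)O1 | intermediate
11 | 6-(2,4-dioxohex-5-en-1-yl)-2,2-dimethyl-4H-1,3-dioxin-4-one | C=CC(=O)CC(=O)CC1=CC(=O)OC(C)(C)O1 | intermediate
12 | 6-[(12Z,14R)-14-acetoxy-2,4-dioxononadec-12-en-1-yl]-2,2-dimethyl-4H-1,3-dioxin-4-one | CCCCC[C@H](/C=C\CCCCCCCC(=O)CC(=O)CC1=CC(=O)OC(C)(C)O1)OC(C)=O | intermediate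
13 | acylketene from 12 by loss of acetone (chain ends in C(=O)CH=C=O) | CCCCC[C@H](/C=C\CCCCCCCC(=O)CC(=O)CC(=O)C=C=O)OC(C)=O | intermediate
14 | 2-(trimethylsilyl)ethyl (15Z,17R)-17-acetoxy-3,5,7-trioxodocos-15-enoate | CCCCC[C@H](/C=C\CCCCCCCC(=O)CC(=O)CC(=O)CC(=O)OCC[Si](C)(C)C)OC(C)=O | intermediate
15 | 2-(trimethylsilyl)ethyl 2-[(8Z,10R)-10-acetoxypentadec-8-en-1-yl]-4,6-dihydroxybenzoate | CCCCC[C@H](/C=C\CCCCCCCc1cc(O)cc(O)c1C(=O)OCC[Si](C)(C)C)OC(C)=O | intermediate
16 | 2-[(8Z,10R)-10-acetoxypentadec-8-en-1-yl]-4,6-dihydroxybenzoic acid | CCCCC[C@H](/C=C\CCCCCCCc1cc(O)cc(O)c1C(=O)O)OC(C)=O | target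

**Totals**
Total step count: 9. Longest linear sequence: 6 steps (1, 2, 3, 4, 8, 9); the dioxinone branch (5, 6, 7) joins at step 8.

**Steps most likely to fail**

Step 8. The primary radical may be lost before it reaches the acceptor (shift of an allylic hydrogen, 6-exo closure onto the Z-alkene, direct reduction). The vinyl diketone may also oligomerise under the radical flux, or the diketo-dioxinone may close early to the acetonide before the ketene stage. The fallback uses no radical: the chain is made two carbons longer at the alkylation stage and joined to the ring-forming chain by a Claisen condensation. It sets out from 1 and 8 and comes back at 12. Compound 1 is alkylated as in step 1 but with 8-bromooctanoic acid to give (R)-11-hydroxyhexadec-9-ynoic acid F1. Lindlar reduction should give (9Z,11R)-11-hydroxyhexadec-9-enoic acid F2. EDC coupling with N,O-dimethylhydroxylamine hydrochloride should give (9Z,11R)-11-hydroxy-N-methoxy-N-methylhexadec-9-enamide F3, and acetylation should give (9Z,11R)-11-acetoxy-N-methoxy-N-methylhexadec-9-enamide F4. The dianion of 8 (LDA, 2.2 equiv, −78 °C) is then acylated at its terminal carbon by F4 in a Claisen-type condensation; the chelated Weinreb amide is expected to react before the hindered secondary acetate. This gives 12, now isolated, which is taken to 15 by the thermal and amine stages of step 8.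

Step 7. The vinyl β-diketone may not survive isolation (Michael-type oligomerisation, over-oxidation of the activated CH2 by the periodinane, aldol closure on silica). In the fallback it is never isolated: the ring is closed first and the fragments are joined on the arene. It sets out from 10 and comes back at 15. Compound 10 is oxidised as in step 7 and the crude 11 is heated at once with 2-(trimethylsilyl)ethanol in toluene. This should give, through 3,5,7-trioxonona-1,8-dien-1-one F5, the ester 2-(trimethylsilyl)ethyl 3,5,7-trioxonon-8-enoate F6, which triethylamine closes to 2-(trimethylsilyl)ethyl 2,4-dihydroxy-6-vinylbenzoate F7, a stable styrene. F7 and 6 are then joined by photoredox decarboxylative hydroalkylation (Ru(bpy)3(PF6)2, Hantzsch ester, blue LEDs). Radical addition to the terminal carbon of the electron-poor vinylarene and hydrogen transfer to the benzylic radical should give 15.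

Step 9. Basic fluoride may also remove the allylic acetate by acyl cleavage. The fallback strips all acyl groups and puts the acetate back by peracetylation and selective aminolysis of the aryl acetates. It sets out from 15 and comes back at 16. Compound 15 is treated with TBAF and then K2CO3 in MeOH to give 2,4-dihydroxy-6-[(8Z,10R)-10-hydroxypentadec-8-en-1-yl]benzoic acid F8. Ac2O in pyridine should give acetic 2,4-diacetoxy-6-[(8Z,10R)-10-acetoxypentadec-8-en-1-yl]benzoic anhydride F9, which aqueous work-up hydrolyses to 2,4-diacetoxy-6-[(8Z,10R)-10-acetoxypentadec-8-en-1-yl]benzoic acid F10. Pyrrolidine (CH2Cl2, 0 °C) should cleave only the two aryl acetates and leave the alkyl acetate, giving 16.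

**Further compounds**
F1 | step 8 | (R)-11-hydroxyhexadec-9-ynoic acid | CCCCC[C@H](C#CCCCCCCCC(=O)O)O
F2 | step 8 | (9Z,11R)-11-hydroxyhexadec-9-enoic acid | CCCCC[C@H](/C=C\CCCCCCCC(=O)O)O
F3 | step 8 | (9Z,11R)-11-hydroxy-N-methoxy-N-methylhexadec-9-enamide | CCCCC[C@H](/C=C\CCCCCCCC(=O)N(C)OC)O
F4 | step 8 | (9Z,11R)-11-acetoxy-N-methoxy-N-methylhexadec-9-enamide | CCCCC[C@H](/C=C\CCCCCCCC(=O)N(C)OC)OC(C)=O
F5 | step 7 | 3,5,7-trioxonona-1,8-dien-1-one | C=CC(=O)CC(=O)CC(=O)C=C=O
F6 | step 7 | 2-(trimethylsilyl)ethyl 3,5,7-trioxonon-8-enoate | C=CC(=O)CC(=O)CC(=O)CC(=O)OCC[Si](C)(C)C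
F7 | step 7 | 2-(trimethylsilyl)ethyl 2,4-dihydroxy-6-vinylbenzoate | C=Cc1cc(O)cc(O)c1C(=O)OCC[Si](C)(C)C
F8 | step 9 | 2,4-dihydroxy-6-[(8Z,10R)-10-hydroxypentadec-8-en-1-yl]benzoic acid | CCCCC[C@H](/C=C\CCCCCCCc1cc(O)cc(O)c1C(=O)O)O
F9 | step 9 | acetic 2,4-diacetoxy-6-[(8Z,10R)-10-acetoxypentadec-8-en-1-yl]benzoic anhydride | CCCCC[C@H](/C=C\CCCCCCCc1cc(OC(C)=O)cc(OC(C)=O)c1C(=O)OC(C)=O)OC(C)=O
F10 | step 9 | 2,4-diacetoxy-6-[(8Z,10R)-10-acetoxypentadec-8-en-1-yl]benzoic acid | CCCCC[C@H](/C=C\CCCCCCCc1cc(OC(C)=O)cc(OC(C)=O)c1C(=O)O)OC(C)=O
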